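(The runs were computed for an exercise, noise included.)

A pitfall in repeating these flasks is to follow how much starting material has gone and forget when the target appears. In the delta run, side product over target is 0.0568 at 1.33 min but 0.201 at 10.0 min, so side product comes late and seems to need target already made.

| flask | starting material | partner | remark | time |
|---|---|---|---|---|
| delta | 0.10 M | 1.2 equiv | run made earlier |  |
| gamma | 0.050 M | 1.2 equiv | run made earlier |  |
| eta | 0.20 M | 1.2 equiv | run made earlier |  |
| alpha | 0.10 M | 2.4 equiv | run made earlier |  |
| grey | 0.10 M | 1.20 equiv (fed, over 25 min) | all else is in the flask from the start; the feed brings no volume worth counting | 30 min |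
| green | 0.10 M | 1.20 equiv (in portions, 2, over 25 min) | first portion at the start, last at 25 min | 30 min |
| red | 0.10 M (fed, over 25 min) | 1.20 equiv | all else is in the flask from the start; the feed brings no volume worth counting | 30 min |
| blue | 0.10 M (fed, over 2.5 min) | 1.20 equiv | all else is in the flask from the start; the feed brings no volume worth counting | 30 min |
| ochre | 0.10 M | 1.20 equiv | everything together at the start | 30 min |

- delta (time / min: target / %, side product / %): 1.33: 26.4, 1.5; 2.50: 45.6, 4.6; 4.00: 61.6, 8.9; 6.00: 71.7, 11.8; 10.0: 80.6, 16.2; 20.0: 83.3, 17.0
- gamma (time / min: target / %, side product / %): 2.50: 41.6, 3.1; 8.00: 79.8, 6.9; 12.0: 87.4, 8.8; 20.0: 91.1, 9.0; 30.0: 91.4, 9.0; 40.0: 91.4, 8.3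
- eta (time / min: target / %, side product / %): 6.00: 64.5, 23.5; 12.0: 69.8, 28.1; 20.0: 71.1, 27.7; 25.0: 70.6, 28.0; 30.0: 70.5, 28.8; 40.0: 71.0, 28.4
- alpha (time / min: target / %, side product / %): 3.00: 54.3, 7.7; 10.0: 79.6, 17.1; 15.0: 82.1, 17.6; 25.0: 82.7, 16.9; 40.0: 82.5, 17.4

(each reading ± 0.5 percentage points)

1. which flask leads in share of target in target plus side product ("all alike" within 1.5 percentage points) (grey / green / red / blue / ochre / all alike)
2. share of target in target plus side product at the end, grey
3. share of target in target plus side product at the end, green
4. share of target in target plus side product at the end, red
5. share of target in target plus side product at the end, blue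
6. share of target in target plus side product at the end, ochre

- percentages count the starting material that a species holds: one side product counts as two

We turn the question round: what must the readings show for a partner feed to change nothing? Starting material would have to wait for partner, so twice the partner should nearly double its rate of loss. Counting what is neither target nor side product, the delta run gives 0.279 min⁻¹ and the alpha run 0.323 min⁻¹, a factor of just 1.16. So we read a first-order first step without partner (the rate-limiting step) and count turnovers: 6.97 lifetimes of starting material fit into the grey feed.

Suppose one partner makes one target, and side product forms as starting material times target. Then steady feeding lets target rise slowly while starting material decays. Summing that product over time gives the overlap W, twice the partner charge divided by the turnovers, which is grey's side product as a fraction of the side product with everything present at the start. For the feed to change nothing, W would have to reach one. It stands at 0.344, about a third. The delta run ended with 17.0% side product, so we expect 5.85% in grey, a share of 94.1%, and grey in the lead.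

The forecast differs: it names red as leader, with grey at 72%, green at 55%, red at 83.4%, blue at 83% and ochre at 83%, and of the partner feeds it says “Partner starvation hurts, since target and starting material then coexist longer”.

The flask that leads is grey, with grey at 94.9%, green at 87.1%, red at 82.4%, blue at 83.2% and ochre at 83.5%.

    starting material + target → side product (k = 0.0123 L mol⁻¹ s⁻¹)
    partner + intermediate → target (k = 0.556 L mol⁻¹ s⁻¹)
    starting material → intermediate (k = 0.00520 s⁻¹)

Grey ends with 5.12% side product against our 5.85% from W. At 15.0 min, grey holds 0.655% starting material and 65.1% target, with 29.3% as intermediate, so a low starting material there does not mean a finished run. The neighbouring flask is grey at 0.25 M starting material, with the equivalents of partner held. Its equivalents and feed time keep W at 0.344, while the charge grows by a factor of 2.50, so if side product grows in step with the charge, the same reckoning gives 14.6% side product. That neighbouring flask ends with 11.9% side product and 88.1% target.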